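**Retrosynthetic overview**

1. Target ⇐ its methyl ester ⇐ 2-ethynyl-dihydropyran (the acrylate is built last by branched-selective methoxycarbonylation of the alkyne) ⇐ unsaturated δ-lactone, whose C6 is lowered from carboxyl to CH2 (iBu2AlH, then ionic hydrogenation).
2. Key disconnection: lactone ⇒ α-homofarnesyl vinylketene silyl acetal + 3-(triisopropylsilyl)propynal. One copper-catalysed vinylogous aldol–lactonisation makes C3–C2 and O1–C6, closes the pyran ring and sets C2 (R).
3. Enabling feature (target locants O1, C2 stereocentre, C3H2, C4H=, C5 chain-bearing, C6H2): C6 is an allylic ether carbon on C5 of the C4=C5 alkene, 1,5 to O1. Raised to the carboxyl level, O1–C2–C3–C4=C5–C6(=O) is a δ-hydroxy-α,β-unsaturated ester, so C3 is the γ-carbon of an ester dienolate and C2=O1 an aldehyde. This polarity puts the chain on C5, where a plain 2-alkyldiene–aldehyde cycloaddition would not put it.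
4. Dienolate precursor ⇐ methyl 2-homofarnesylbut-2-enoate ⇐ B-alkyl Suzuki–Miyaura coupling of methyl 2-bromobut-2-enoate with the 9-BBN adduct of the farnesal-derived tetraene ⇐ (2E,6E)-farnesol.
5. Ring order: the pyran ring is the only ring and is formed in the key step; all later steps change only the oxidation level at C6 or the C2 side arm.

Key step: step 5

Assumption: the bromo ester and the silyl ynal used below are taken as catalogue chemicals; "homofarnesyl" means (3E,7E)-4,8,12-trimethyltrideca-3,7,11-trien-1-yl, and the locants C2–C6 in the text always refer to the pyran ring of the target.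

**Route**

Step 1
Reactants: 1 (2E,6E)-farnesol
Product: 2 (2E,6E)-farnesal
Conditions: TEMPO (10 mol %), PhI(OAc)2 (1.1 equiv), CH2Cl2, rt
Reagents that add atoms: none
Why: the oxoammonium-mediated (TEMPO/hypervalent iodine) oxidation takes the primary allylic alcohol to the enal under near-neutral conditions, so neither the 2E alkene nor the remote trisubstituted alkenes should be touched.

Step 2
Reactants: 2 (2E,6E)-farnesal
Product: 3 (3E,7E)-4,8,12-trimethyltrideca-1,3,7,11-tetraene
Conditions: Ph3PCH3Br, KOtBu, THF, 0 °C → rt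
Reagents that add atoms: methyltriphenylphosphonium bromide, C[P+](c1ccccc1)(c1ccccc1)c1ccccc1.[Br-]
Why: Wittig methylenation of the enal carbonyl by the non-stabilised ylide is a 1,2-process that should leave the E alkene intact and deliver the terminal 1,3-diene.

Step 3
Reactants: 3 (3E,7E)-4,8,12-trimethyltrideca-1,3,7,11-tetraene; 4 methyl (2Z)-2-bromobut-2-enoate
Product: 6 methyl (2E)-2-homofarnesylbut-2-enoate, via B-homofarnesyl-9-BBN 5 (not isolated)
Conditions: 9-BBN-H (1.05 equiv), THF, 0 °C → rt; then 4, Pd(dppf)Cl2 (5 mol %), AsPh3 (5 mol %), Cs2CO3, DMF/H2O, rt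
Reagents that add atoms: none
Why: 9-BBN should add anti-Markovnikov to the only monosubstituted alkene (the diene terminus), and the primary alkylborane then undergoes B-alkyl Suzuki–Miyaura coupling with the α-bromo enoate with retention of alkene geometry, which step 4 erases anyway.

Step 4
Reactants: 6 methyl (2E)-2-homofarnesylbut-2-enoate
Product: 8 [(1-methoxy-2-homofarnesylbuta-1,3-dien-1-yl)oxy]trimethylsilane (ketene acetal isomers), via lithium dienolate 7 (not isolated)
Conditions: LiN(iPr)2 (1.1 equiv), DMPU, THF, −78 °C; then Me3SiCl, −78 °C → rt; pentane, filtration, used crude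
Reagents that add atoms: chlorotrimethylsilane, C[Si](C)(C)Cl
Why: kinetic γ-deprotonation of the α-branched enoate (conjugate addition of the amide is disfavoured by the α-substituent and DMPU) and O-silylation of the ester dienolate give the vinylketene silyl acetal, whose ketene-acetal geometry is of no consequence.

Step 5
Reactants: 8 [(1-methoxy-2-homofarnesylbuta-1,3-dien-1-yl)oxy]trimethylsilane; 9 3-(triisopropylsilyl)prop-2-ynal
Product: 12 (6R)-3-homofarnesyl-6-[(triisopropylsilyl)ethynyl]-5,6-dihydro-2H-pyran-2-one, via copper dienolate 10 (not isolated), via copper aldolate 11 (not isolated)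
Conditions: CuCl (10 mol %), NaOtBu (10 mol %), Tol-BINAP (11 mol %, as the single enantiomer that gives 12), THF, −78 → −30 °C
Reagents that add atoms: none
Why: the copper alkoxide exchanges with the silyl ketene acetal to give the monovalent copper–bisphosphine dienolate 10, whose γ-carbon (future C3) adds 1,2 to the Re face of ynal 9 through a closed transition state that leaves the new enoate Z, and aldolate 11 then acylates itself on the neighbouring methyl ester, expelling copper methoxide, which desilylates the next molecule of 8 and turns the cycle over. The closest known reaction type is the monovalent-copper–bisphosphine-catalysed asymmetric vinylogous Mukaiyama aldol reaction of ester-derived silyl dienolates with conjugated aldehydes, in which 5,6-dihydropyran-2-ones form directly. The single ring closes by 6-exo-trig acyl substitution (O1 onto C6), so the step is a stepwise formal oxa-[4+2] that makes C3–C2 first and O1–C6 second. The only stereocentre, C2 (R), is set under catalyst control by the C2-symmetric bisphosphine on copper; whichever Tol-BINAP antipode delivers this configuration is taken, the sense being shown by the first assay. The step needs γ- over α-attack, which the α-alkyl chain secures because α-attack would build a quaternary centre; Z geometry, which the closed transition state provides and which alone allows lactonisation and release of the chain-carrying methoxide; and 1,2- over 1,4-addition to the ynal, which the bulky triisopropylsilyl group at the alkyne terminus enforces.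

Step 6
Reactants: 12 (6R)-3-homofarnesyl-6-[(triisopropylsilyl)ethynyl]-5,6-dihydro-2H-pyran-2-one
Product: 13 (6R)-3-homofarnesyl-6-[(triisopropylsilyl)ethynyl]-5,6-dihydro-2H-pyran-2-ol (both anomers)
Conditions: iBu2AlH (1.1 equiv), CH2Cl2, −78 °C; aqueous potassium sodium tartrate
Reagents that add atoms: none
Why: 1,2-hydride addition of the aluminium hydride to the unsaturated lactone should stop at the aluminium hemiacetal at −78 °C and give the lactol on work-up, with the alkynylsilane, the alkenes and C2 untouched.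

Step 7
Reactants: 13 (6R)-3-homofarnesyl-6-[(triisopropylsilyl)ethynyl]-5,6-dihydro-2H-pyran-2-ol
Product: 15 triisopropyl{[(2R)-5-homofarnesyl-3,6-dihydro-2H-pyran-2-yl]ethynyl}silane, via oxocarbenium ion 14 (not isolated)
Conditions: Et3SiH (5 equiv), BF3·OEt2 (2 equiv, Lewis-acid promoter), CH2Cl2, −78 → −40 °C
Reagents that add atoms: none
Why: in this ionic hydrogenation the Lewis acid ionises the anomeric hydroxyl to the alkene-conjugated cyclic oxocarbenium ion, which the silane should reduce at C6, the carbon on oxygen, leaving the C4=C5 alkene where the target has it and the remote C2 centre untouched.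

Step 8
Reactants: 15 triisopropyl{[(2R)-5-homofarnesyl-3,6-dihydro-2H-pyran-2-yl]ethynyl}silane
Product: 16 (2R)-2-ethynyl-5-homofarnesyl-3,6-dihydro-2H-pyran
Conditions: Bu4NF (1.2 equiv), THF, 0 °C
Reagents that add atoms: none
Why: fluoride-induced protodesilylation cleaves the C(sp)–Si bond, and the allylic ether and the alkenes are inert to it.

Step 9
Reactants: 16 (2R)-2-ethynyl-5-homofarnesyl-3,6-dihydro-2H-pyran
Product: 17 methyl 2-[(2R)-5-homofarnesyl-3,6-dihydro-2H-pyran-2-yl]prop-2-enoate
Conditions: Pd(OAc)2 (1 mol %), 2-(diphenylphosphino)pyridine (20 mol %), CH3SO3H (20 mol %), CO (20 bar), MeOH/CH2Cl2, 45 °C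
Reagents that add atoms: carbon monoxide, [C-]#[O+]; methanol, CO
Why: palladium-catalysed Markovnikov hydromethoxycarbonylation of a terminal alkyne with the pyridylphosphine ligand places the ester on the internal carbon to give the 2-substituted acrylate, the alkyne reacting far faster than the trisubstituted alkenes and the basic phosphine buffering the acid.

Step 10
Reactants: 17 methyl 2-[(2R)-5-homofarnesyl-3,6-dihydro-2H-pyran-2-yl]prop-2-enoate
Product: 18 2-[(2R)-5-homofarnesyl-3,6-dihydro-2H-pyran-2-yl]prop-2-enoic acid (CNP0171598.2)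
Conditions: LiOH (3 equiv), THF/H2O, 0 °C → rt; then 1 M HCl to pH 3, 0 °C
Reagents that add atoms: lithium hydroxide, [Li+].[OH-]
Why: saponification (acyl–oxygen cleavage by hydroxide) of the unhindered methyl ester frees the acid, and C2, whose hydrogen is cross-conjugated and not acidic, should keep its configuration.

**Compound list**

1 | (2E,6E)-farnesol | OC/C=C(\C)CC/C=C(\C)CCC=C(C)C | starting material
2 | (2E,6E)-farnesal | O=C/C=C(\C)CC/C=C(\C)CCC=C(C)C | intermediate
3 | (3E,7E)-4,8,12-trimethyltrideca-1,3,7,11-tetraene | C=C/C=C(\C)CC/C=C(\C)CCC=C(C)C | intermediate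
4 | methyl (2Z)-2-bromobut-2-enoate | C/C=C(\Br)C(=O)OC | starting material
5 | 9-homofarnesyl-9-borabicyclo[3.3.1]nonane | B1(CC/C=C(\C)CC/C=C(\C)CCC=C(C)C)C2CCCC1CCC2 | intermediate
6 | methyl (2E)-2-homofarnesylbut-2-enoate | C/C=C(\CC/C=C(\C)CC/C=C(\C)CCC=C(C)C)C(=O)OC | intermediate
7 | lithium dienolate of 6 (lithium 1-methoxy-2-homofarnesylbuta-1,3-dien-1-olate) | [Li]OC(OC)=C(CC/C=C(\C)CC/C=C(\C)CCC=C(C)C)C=C | intermediate
8 | [(1-methoxy-2-homofarnesylbuta-1,3-dien-1-yl)oxy]trimethylsilane (ketene acetal isomers) | C=CC(CC/C=C(\C)CC/C=C(\C)CCC=C(C)C)=C(OC)O[Si](C)(C)C | intermediate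
9 | 3-(triisopropylsilyl)prop-2-ynal | CC(C)[Si](C(C)C)(C(C)C)C#CC=O | starting material
10 | copper dienolate (monovalent copper 1-methoxy-2-homofarnesylbuta-1,3-dien-1-olate, bisphosphine omitted) | [Cu]OC(OC)=C(CC/C=C(\C)CC/C=C(\C)CCC=C(C)C)C=C | intermediate
11 | copper aldolate (monovalent copper alkoxide of methyl (2Z,5R)-5-hydroxy-2-homofarnesyl-7-(triisopropylsilyl)hept-2-en-6-ynoate, bisphosphine omitted) | CC(C)[Si](C(C)C)(C(C)C)C#C[C@H](O[Cu])C/C=C(/CC/C=C(\C)CC/C=C(\C)CCC=C(C)C)C(=O)OC | intermediate
12 | (6R)-3-homofarnesyl-6-[(triisopropylsilyl)ethynyl]-5,6-dihydro-2H-pyran-2-one | CC(C)[Si](C(C)C)(C(C)C)C#C[C@H]1CC=C(CC/C=C(\C)CC/C=C(\C)CCC=C(C)C)C(=O)O1 | intermediate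
13 | (6R)-3-homofarnesyl-6-[(triisopropylsilyl)ethynyl]-5,6-dihydro-2H-pyran-2-ol (both anomers) | CC(C)[Si](C(C)C)(C(C)C)C#C[C@H]1CC=C(CC/C=C(\C)CC/C=C(\C)CCC=C(C)C)C(O)O1 | intermediate
14 | (2R)-5-homofarnesyl-2-[(triisopropylsilyl)ethynyl]-2,3-dihydropyrylium (oxocarbenium ion) | CC(C)[Si](C(C)C)(C(C)C)C#C[C@H]1CC=C(CC/C=C(\C)CC/C=C(\C)CCC=C(C)C)C=[O+]1 | intermediate
15 | triisopropyl{[(2R)-5-homofarnesyl-3,6-dihydro-2H-pyran-2-yl]ethynyl}silane | CC(C)[Si](C(C)C)(C(C)C)C#C[C@H]1CC=C(CC/C=C(\C)CC/C=C(\C)CCC=C(C)C)CO1 | intermediate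
16 | (2R)-2-ethynyl-5-homofarnesyl-3,6-dihydro-2H-pyran | C#C[C@H]1CC=C(CC/C=C(\C)CC/C=C(\C)CCC=C(C)C)CO1 | intermediate
17 | methyl 2-[(2R)-5-homofarnesyl-3,6-dihydro-2H-pyran-2-yl]prop-2-enoate | C=C(C(=O)OC)[C@H]1CC=C(CC/C=C(\C)CC/C=C(\C)CCC=C(C)C)CO1 | intermediate
18 | 2-[(2R)-5-homofarnesyl-3,6-dihydro-2H-pyran-2-yl]prop-2-enoic acid | C=C(C(=O)O)[C@H]1CC=C(CC/C=C(\C)CC/C=C(\C)CCC=C(C)C)CO1 | target

**Step count and risks**

Total step count: 10. Longest linear sequence: 10 steps (1 → 18).

Three steps most likely to fail: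

Step 5. Facial discrimination at the ynal may be too low with the α-branched copper dienolate, or silyl transfer to the copper aldolate may outrun lactonisation, so the methoxide chain carrier is lost and the cycle stalls. The fallback uses a different ring-closing logic; it sets out from ynal 9 and borane 5 and comes back to the route at lactone 12. Asymmetric allylboration of 9 with the Re-face-selective antipode of B-allyldiisopinocampheylborane (Et2O, −78 °C; then NaOH, H2O2) should give (3R)-1-(triisopropylsilyl)hex-5-en-1-yn-3-ol F1. Borane 5 is coupled with methyl 2-bromoacrylate under the conditions of step 3 to give methyl 2-homofarnesylprop-2-enoate F2, which LiOH (THF/H2O) hydrolyses to 2-homofarnesylprop-2-enoic acid F3. Esterification of F1 with F3 (DCC, DMAP, CH2Cl2) gives (3R)-1-(triisopropylsilyl)hex-5-en-1-yn-3-yl 2-homofarnesylprop-2-enoate F4. Ring-closing metathesis with second-generation Grubbs catalyst (CH2Cl2, 40 °C) then forms C4=C5 and gives 12.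

Step 7. The conjugated oxocarbenium ion may be intercepted by the nearest side-chain alkene (cation–olefin cyclisation), or hydride may be delivered at C4 instead of C6, which would move the ring alkene. The fallback avoids any cation; it sets out from lactone 12 and comes back at 15. Excess iBu2AlH (3 equiv, CH2Cl2, −78 → 0 °C) reduces 12 to (2Z,5R)-2-homofarnesyl-7-(triisopropylsilyl)hept-2-en-6-yne-1,5-diol F5. The primary allylic hydroxyl is converted selectively into the chloride (CH3SO2Cl, LiCl, 2,4,6-collidine, DMF, 0 °C) to give (3R,5Z)-7-chloro-6-homofarnesyl-1-(triisopropylsilyl)hept-5-en-1-yn-3-ol F6. NaH (THF, 0 °C) closes O1–C6 by Williamson etherification (6-exo-tet) and gives 15; the C2–O bond is never broken, so the configuration is kept.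

Step 9. Acid- or palladium-hydride-induced isomerisation or cyclisation of the polyene chain may occur, or branched selectivity may erode. The fallback is base-mediated throughout; it sets out from alkyne 16 and comes back at target 18, bypassing ester 17. Copper-catalysed α-selective protoboration ((SIMes)CuCl 5 mol %, NaOtBu, B2pin2, MeOH, THF, rt) should give the internal alkenylboronate 2-{1-[(2R)-5-homofarnesyl-3,6-dihydro-2H-pyran-2-yl]ethenyl}-4,4,5,5-tetramethyl-1,3,2-dioxaborolane F7. Copper-catalysed carboxylation of F7 with CO2 ((IPr)CuCl 5 mol %, KOtBu, CO2 1 atm, THF, 70 °C; then dilute HCl) gives 18.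

**Further compounds**

F1 | step 5 | (3R)-1-(triisopropylsilyl)hex-5-en-1-yn-3-ol | CC(C)[Si](C(C)C)(C(C)C)C#C[C@H](O)CC=C
F2 | step 5 | methyl 2-homofarnesylprop-2-enoate | C=C(CC/C=C(\C)CC/C=C(\C)CCC=C(C)C)C(=O)OC
F3 | step 5 | 2-homofarnesylprop-2-enoic acid | C=C(CC/C=C(\C)CC/C=C(\C)CCC=C(C)C)C(=O)O
F4 | step 5 | (3R)-1-(triisopropylsilyl)hex-5-en-1-yn-3-yl 2-homofarnesylprop-2-enoate | CC(C)[Si](C(C)C)(C(C)C)C#C[C@H](OC(=O)C(=C)CC/C=C(\C)CC/C=C(\C)CCC=C(C)C)CC=C
F5 | step 7 | (2Z,5R)-2-homofarnesyl-7-(triisopropylsilyl)hept-2-en-6-yne-1,5-diol | CC(C)[Si](C(C)C)(C(C)C)C#C[C@H](O)C/C=C(/CC/C=C(\C)CC/C=C(\C)CCC=C(C)C)CO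
F6 | step 7 | (3R,5Z)-7-chloro-6-homofarnesyl-1-(triisopropylsilyl)hept-5-en-1-yn-3-ol | CC(C)[Si](C(C)C)(C(C)C)C#C[C@H](O)C/C=C(/CC/C=C(\C)CC/C=C(\C)CCC=C(C)C)CCl
F7 | step 9 | 2-{1-[(2R)-5-homofarnesyl-3,6-dihydro-2H-pyran-2-yl]ethenyl}-4,4,5,5-tetramethyl-1,3,2-dioxaborolane | C=C(B2OC(C)(C)C(C)(C)O2)[C@H]1CC=C(CC/C=C(\C)CC/C=C(\C)CCC=C(C)C)CO1
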